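27 is the ring tautomer of hydroxy enone 26. Cutting the alkenyl–carbinol bond next to the hemiketal carbon (alkenylchromium addition to an aldehyde, then oxidation) gives lactol 12 (ring A = cyclohexane, ring B = oxepane of the left bicycle) and alkenyl iodide 23 (ring C = cyclohexane, ring D = oxepanone of the right bicycle).
Ring B of 12 is traced back by a Baeyer–Villiger oxygen insertion to trans-decalone 10. Ring A of that decalone is built on a cyclohexanone enolate by a vinylphosphonium annulation (Michael addition, then intramolecular Wittig ring closure, step 3); the enolate precursor 4 comes from an enantioselective Mukaiyama–Michael addition to 1.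
Feature that makes the key step possible: in ring A the three CH2 groups are an unfunctionalised chain between two fully substituted carbons, the gem-dimethyl carbon and the ring-fusion carbon that bears CH3 and the ring B oxygen. With that oxygen replaced by a ketone carbon, the ring-fusion carbon is an enolate carbon, the CH2 beside the gem-dimethyl carbon can be a non-enolisable neopentyl aldehyde, and the other two CH2 groups are the vinylphosphonium unit; ring A therefore closes between the CH2 beside the gem-dimethyl carbon and the middle CH2 (as C=C, hydrogenated in step 5).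
Rings D and C of 23 are formed in one operation by a silyl-triflate-promoted epoxide-opening cascade of the bis-epoxide of (E)-geranylacetone, terminated by its enol silane; the axial side arm and the tertiary carbinol follow from α′-alkylation and methyl addition.
Order of ring formation: ring A (step 3), then ring B as lactone (step 6); rings D and C together (step 10); ring B hemiketal on the final oxidation (step 18).

Key step: step 3

Assumption: hydroxy enone 26 is taken to close spontaneously to the seven-membered hemiketal of the target as its thermodynamically preferred ring tautomer, and the enantiomer of the step 1 catalyst that delivers the (1S) adduct is fixed in a first screen.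

Step 1
Reactants: 1 2-methylcyclohex-2-en-1-one; 2 1-methoxy-2-methyl-1-(trimethylsilyloxy)prop-1-ene
Product: 3 methyl 2-methyl-2-[(1S)-2-methyl-3-(trimethylsilyloxy)cyclohex-2-en-1-yl]propanoate
Conditions: chiral oxazaborolidinium triflimide [B-(o-tolyl)oxazaborolidine from α,α-diphenylprolinol, activated with Tf2NH, 20 mol %; enantiomer chosen for the (1S) adduct], Ph3PO (25 mol %), toluene, −20 °C; non-aqueous work-up (pentane, Et3N-deactivated silica)
Reagents that add atoms: none
Why: Catalytic enantioselective Mukaiyama–Michael addition: the cationic chiral Lewis acid binds the enone carbonyl and shields one face of the β-carbon, so the ketene silyl acetal should add from the open face to set the ring stereocentre (1S), and silyl transfer leaves the ketone regiospecifically masked as the tetrasubstituted silyl enol ether that step 3 needs.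

Step 2
Reactants: 3 methyl 2-methyl-2-[(1S)-2-methyl-3-(trimethylsilyloxy)cyclohex-2-en-1-yl]propanoate
Product: 4 2-methyl-2-[(1S)-2-methyl-3-(trimethylsilyloxy)cyclohex-2-en-1-yl]propanal
Conditions: i-Bu2AlH (1.1 equiv), CH2Cl2, −78 °C; then MeOH, aq. KNaC4H4O6 (pH 7)
Reagents that add atoms: none
Why: Partial reduction of a hindered α-quaternary methyl ester with i-Bu2AlH stops at the tetrahedral aluminium acetal at −78 °C and releases the neopentyl aldehyde on work-up, while the silyl enol ether protects the ketone (ester-to-aldehyde reduction).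

Step 3
Reactants: 4 2-methyl-2-[(1S)-2-methyl-3-(trimethylsilyloxy)cyclohex-2-en-1-yl]propanal; 5 vinyltriphenylphosphonium bromide
Product: 8 (4aR,8aR)-5,5,8a-trimethyl-3,4,4a,5,8,8a-hexahydronaphthalen-1(2H)-one, via caesium enolate 6 (not isolated), via phosphorus ylide 7 (not isolated)
Conditions: CsF (1.5 equiv, dried), MeCN–THF, 0 °C, then 50 °C
Reagents that add atoms: none
Why: Fluoride cleaves the Si–O bond to give the tetrasubstituted enolate 6, whose α-carbon adds to the vinylphosphonium salt (Michael addition) to form ylide 7 and the first C–C bond; the ylide carbon then attacks the pendant aldehyde and the oxaphosphetane collapses to the ring A alkene and Ph3PO (intramolecular Wittig olefination). The closest known reaction type is the vinylphosphonium annulation of enolates that carry a carbonyl group (conjugate addition followed by intramolecular Wittig reaction). Ring A is closed in the 6-exo-trig mode, the ylide carbon adding to the C=O carbon, and the new ring bond is the C=C between the former aldehyde carbon and the ylide carbon. The new quaternary ring-fusion centre (8aR) is controlled by the existing neighbouring stereocentre: the planar enolate should be alkylated anti to the adjacent 2-methyl-1-oxopropan-2-yl group, which gives the trans ring fusion. The step needs C- over O-alkylation and Wittig closure over aldol pathways; the aldehyde is neopentyl and non-enolisable, and both its aldol reaction with the enolate of the same molecule and a Wittig attack of the ylide on the ring ketone would need a four-membered ring, so only the six-membered closure is open.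

Step 4
Reactants: 8 (4aR,8aR)-5,5,8a-trimethyl-3,4,4a,5,8,8a-hexahydronaphthalen-1(2H)-one
Product: 9 (4aR,8aR)-5,5,8a-trimethyl-2-methylidene-3,4,4a,5,8,8a-hexahydronaphthalen-1(2H)-one
Conditions: (CH2O)n, N-methylanilinium trifluoroacetate, THF, reflux
Reagents that add atoms: formaldehyde (as paraformaldehyde), C=O
Why: Mannich-type α-methylenation: the ketone has a single enolisable position (the other α-carbon is quaternary), so the iminium ion from formaldehyde and the amine salt is attacked there and amine elimination gives the exocyclic enone.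

Step 5
Reactants: 9 (4aR,8aR)-5,5,8a-trimethyl-2-methylidene-3,4,4a,5,8,8a-hexahydronaphthalen-1(2H)-one
Product: 10 (2R,4aR,8aR)-2,5,5,8a-tetramethyloctahydronaphthalen-1(2H)-one
Conditions: H2 (1 atm), 10 % Pd/C, EtOAc, rt
Reagents that add atoms: none
Why: Heterogeneous catalytic hydrogenation saturates the ring A alkene and should add hydrogen to the exocyclic enone from the face opposite the axial angular methyl group, so the new 2-methyl group ends up axial and cis to the angular methyl (2R), the less stable epimer formed under kinetic control.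

Step 6
Reactants: 10 (2R,4aR,8aR)-2,5,5,8a-tetramethyloctahydronaphthalen-1(2H)-one
Product: 11 (3R,5aR,9aR)-3,6,6,9a-tetramethyloctahydro-1-benzoxepin-2(3H)-one
Conditions: mCPBA, NaHCO3, CH2Cl2, rt
Reagents that add atoms: 3-chloroperoxybenzoic acid (mCPBA), OOC(=O)c1cccc(Cl)c1
Why: Baeyer–Villiger oxidation: the quaternary ring-fusion carbon migrates in preference to the secondary one and with retention of configuration, which inserts oxygen between it and the carbonyl carbon and turns the decalone into the trans-fused seven-membered lactone of ring B.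

Step 7
Reactants: 11 (3R,5aR,9aR)-3,6,6,9a-tetramethyloctahydro-1-benzoxepin-2(3H)-one
Product: 12 (3R,5aR,9aR)-3,6,6,9a-tetramethyldecahydro-1-benzoxepin-2-ol (lactol; both anomers)
Conditions: i-Bu2AlH (1.1 equiv), CH2Cl2, −78 °C; aq. KNaC4H4O6
Reagents that add atoms: none
Why: Half-reduction of the lactone with i-Bu2AlH gives an aluminium lactolate that is stable at −78 °C and releases the lactol (masked hydroxy aldehyde) on work-up.

Step 8
Reactants: 13 (E)-geranylacetone
Product: 14 4-[(2R,3R)-3-{2-[(2R)-3,3-dimethyloxiran-2-yl]ethyl}-3-methyloxiran-2-yl]butan-2-one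
Conditions: D-fructose-derived ketone catalyst (1,2:4,5-di-O-isopropylidene-β-D-erythro-2,3-hexodiulo-2,6-pyranose, 30 mol %), KHSO5 (as Oxone), K2CO3, Bu4NHSO4, MeCN–CH2(OMe)2–aq. Na2B4O7 buffer, 0 °C
Reagents that add atoms: potassium peroxymonosulfate (KHSO5), [K+].[O-]S(=O)(=O)OO
Why: Shi asymmetric epoxidation: the chiral dioxirane should epoxidise both trisubstituted alkenes through a spiro transition state on the same face, giving the (R,R)-epoxide of the E-alkene and the (R)-epoxide of the terminal alkene.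

Step 9
Reactants: 14 4-[(2R,3R)-3-{2-[(2R)-3,3-dimethyloxiran-2-yl]ethyl}-3-methyloxiran-2-yl]butan-2-one
Product: 15 triethyl({4-[(2R,3R)-3-{2-[(2R)-3,3-dimethyloxiran-2-yl]ethyl}-3-methyloxiran-2-yl]but-1-en-2-yl}oxy)silane
Conditions: LiN(i-Pr)2, THF, −78 °C; then Et3SiCl, Et3N, −78 °C
Reagents that add atoms: chlorotriethylsilane, CC[Si](Cl)(CC)CC
Why: Kinetic deprotonation of the methyl ketone at the methyl group and O-silylation give the terminal silyl enol ether; the epoxides are inert to the amide base at −78 °C.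

Step 10
Reactants: 15 triethyl({4-[(2R,3R)-3-{2-[(2R)-3,3-dimethyloxiran-2-yl]ethyl}-3-methyloxiran-2-yl]but-1-en-2-yl}oxy)silane
Product: 16 (3R,5aR,9aR)-2,2,5a-trimethyl-3-(triethylsilyloxy)octahydro-1-benzoxepin-7(2H)-one
Conditions: Et3SiOTf (1.1 equiv), 2,6-di-tert-butyl-4-methylpyridine, CH2Cl2, −78 °C
Reagents that add atoms: none
Why: Lewis-acid-promoted tandem oxa-/carbacyclisation of a polyepoxide: silylation of the terminal epoxide triggers attack of the internal epoxide oxygen at its tertiary carbon (oxepane, ring D), and the bicyclic epoxonium ion is opened at its tertiary carbon with inversion by the enol silane carbon (ring C), so the epoxide configurations translate into the trans ring fusion (5aR,9aR) while the silyl group is relayed to the new secondary oxygen.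

Step 11
Reactants: 16 (3R,5aR,9aR)-2,2,5a-trimethyl-3-(triethylsilyloxy)octahydro-1-benzoxepin-7(2H)-one
Product: 18 (3R,5aR,9aR)-2,2,5a-trimethyl-3-(triethylsilyloxy)-3,4,5,5a,6,9a-hexahydro-1-benzoxepin-7(2H)-one, via trimethylsilyl enol ether 17 (not isolated)
Conditions: LiN(i-Pr)2, Me3SiCl, THF, −78 °C; then Pd(OAc)2 (1.05 equiv), MeCN, rt
Reagents that add atoms: none
Why: Saegusa–Ito oxidation: kinetic deprotonation occurs at the CH2 remote from the quaternary carbon, and the silyl enol ether is dehydrogenated by Pd(OAc)2 through an oxa-π-allylpalladium intermediate and β-hydride elimination, which blocks that side of the ketone as an enone.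

Step 12
Reactants: 18 (3R,5aR,9aR)-2,2,5a-trimethyl-3-(triethylsilyloxy)-3,4,5,5a,6,9a-hexahydro-1-benzoxepin-7(2H)-one
Product: 19 (3R,5aR,6R,9aR)-6-[(benzyloxy)methyl]-2,2,5a-trimethyl-3-(triethylsilyloxy)-3,4,5,5a,6,9a-hexahydro-1-benzoxepin-7(2H)-one
Conditions: LiN(i-Pr)2, THF, −78 °C; then BnOCH2Cl, DMPU, −78 to −20 °C
Reagents that add atoms: benzyl chloromethyl ether, ClCOCc1ccccc1
Why: Kinetic α′-deprotonation of the enone gives the cross-conjugated lithium enolate, which should be C-alkylated on the face opposite the axial angular methyl group (stereoelectronically preferred axial attack), placing the new side chain trans to that methyl group (6R).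

Step 13
Reactants: 19 (3R,5aR,6R,9aR)-6-[(benzyloxy)methyl]-2,2,5a-trimethyl-3-(triethylsilyloxy)-3,4,5,5a,6,9a-hexahydro-1-benzoxepin-7(2H)-one
Product: 20 (3R,5aR,6R,7S,9aR)-6-[(benzyloxy)methyl]-2,2,5a,7-tetramethyl-3-(triethylsilyloxy)-2,3,4,5,5a,6,7,9a-octahydro-1-benzoxepin-7-ol
Conditions: MeLi, CeCl3 (anhydrous), THF, −78 °C; aq. NH4Cl
Reagents that add atoms: methyllithium, [Li]C
Why: 1,2-Addition of the weakly basic organocerium reagent to the enone carbonyl: the axial trajectory is blocked by the 1,3-related axial angular methyl group, so methyl should enter equatorially and the tertiary hydroxyl end up axial, cis to the angular methyl and trans to the benzyloxymethyl group (7S).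

Step 14
Reactants: 20 (3R,5aR,6R,7S,9aR)-6-[(benzyloxy)methyl]-2,2,5a,7-tetramethyl-3-(triethylsilyloxy)-2,3,4,5,5a,6,7,9a-octahydro-1-benzoxepin-7-ol
Product: 21 (3R,5aR,6R,7S,9aR)-6-(hydroxymethyl)-2,2,5a,7-tetramethyldecahydro-1-benzoxepine-3,7-diol
Conditions: H2 (1 atm), 10 % Pd/C, MeOH, rt; then 1 M HCl, rt
Reagents that add atoms: none
Why: Hydrogenation over Pd/C saturates the ring alkene and hydrogenolyses the benzyl ether, and the dilute acid then hydrolyses the triethylsilyl ether; no stereocentre is touched.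

Step 15
Reactants: 21 (3R,5aR,6R,7S,9aR)-6-(hydroxymethyl)-2,2,5a,7-tetramethyldecahydro-1-benzoxepine-3,7-diol
Product: 22 (5aR,6S,7S,9aR)-7-hydroxy-2,2,5a,7-tetramethyl-3-oxodecahydro-1-benzoxepine-6-carbaldehyde
Conditions: Dess–Martin periodinane (2.5 equiv), NaHCO3, CH2Cl2, 0 °C to rt
Reagents that add atoms: none
Why: Dess–Martin oxidation converts the primary alcohol into the aldehyde and the secondary alcohol into the ring D ketone under buffered, non-basic conditions, which should spare the tertiary alcohol and the epimerisable β-hydroxy aldehyde.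

Step 16
Reactants: 22 (5aR,6S,7S,9aR)-7-hydroxy-2,2,5a,7-tetramethyl-3-oxodecahydro-1-benzoxepine-6-carbaldehyde
Product: 23 (5aR,6S,7S,9aR)-7-hydroxy-6-[(E)-2-iodoethenyl]-2,2,5a,7-tetramethyloctahydro-1-benzoxepin-3(2H)-one
Conditions: CrCl2 (6 equiv), CHI3 (2 equiv), THF, 0 °C to rt
Reagents that add atoms: iodoform, IC(I)I
Why: Takai olefination: the geminal dichromium species from CHI3 and CrCl2 adds to the aldehyde chemoselectively (ketones react far more slowly) and elimination gives the (E)-alkenyl iodide.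

Step 17
Reactants: 23 (5aR,6S,7S,9aR)-7-hydroxy-6-[(E)-2-iodoethenyl]-2,2,5a,7-tetramethyloctahydro-1-benzoxepin-3(2H)-one; 12 (3R,5aR,9aR)-3,6,6,9a-tetramethyldecahydro-1-benzoxepin-2-ol
Product: 25 (5aR,6S,7S,9aR)-7-hydroxy-6-{(1E,4R)-3-hydroxy-6-[(1R,2R)-2-hydroxy-2,6,6-trimethylcyclohexyl]-4-methylhex-1-en-1-yl}-2,2,5a,7-tetramethyloctahydro-1-benzoxepin-3(2H)-one (both carbinol epimers), via open-chain hydroxy aldehyde 24 (not isolated)
Conditions: CrCl2 (4 equiv), NiCl2 (1 mol %), DMSO, rt; aqueous work-up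
Reagents that add atoms: none
Why: Nozaki–Hiyama–Kishi coupling: nickel-catalysed formation of the alkenylchromium reagent and its addition to the aldehyde form of the lactol tolerate the free tertiary alcohols and the ketone; the new carbinol centre is formed without control, which does not matter because it is oxidised in step 18.

Step 18
Reactants: 25 (5aR,6S,7S,9aR)-7-hydroxy-6-{(1E,4R)-3-hydroxy-6-[(1R,2R)-2-hydroxy-2,6,6-trimethylcyclohexyl]-4-methylhex-1-en-1-yl}-2,2,5a,7-tetramethyloctahydro-1-benzoxepin-3(2H)-one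
Product: 27 CNP0307967.2 (target), via open hydroxy enone 26 (not isolated)
Conditions: MnO2 (activated, excess), CH2Cl2, rt; brief equilibration on silica
Reagents that add atoms: none
Why: Selective oxidation of the allylic alcohol by MnO2 gives the E-enone, whose carbonyl should be captured by the tertiary hydroxyl of ring A to close the seven-membered hemiketal (ring B) under thermodynamic control, with the anomeric hydroxyl cis to the neighbouring methyl group as in the target.

Compound list
1 | 2-methylcyclohex-2-en-1-one | CC1=CCCCC1=O | starting material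
2 | 1-methoxy-2-methyl-1-(trimethylsilyloxy)prop-1-ene (ketene silyl acetal of methyl isobutyrate) | COC(O[Si](C)(C)C)=C(C)C | starting material
3 | methyl 2-methyl-2-[(1S)-2-methyl-3-(trimethylsilyloxy)cyclohex-2-en-1-yl]propanoate | COC(=O)C(C)(C)[C@H]1CCCC(O[Si](C)(C)C)=C1C | intermediate
4 | 2-methyl-2-[(1S)-2-methyl-3-(trimethylsilyloxy)cyclohex-2-en-1-yl]propanal | O=CC(C)(C)[C@H]1CCCC(O[Si](C)(C)C)=C1C | intermediate
5 | vinyltriphenylphosphonium bromide | C=C[P+](c1ccccc1)(c1ccccc1)c1ccccc1.[Br-] | starting material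
6 | caesium (3S)-2-methyl-3-(2-methyl-1-oxopropan-2-yl)cyclohex-1-en-1-olate | O=CC(C)(C)[C@H]1CCCC([O-])=C1C.[Cs+] | intermediate
7 | 2-methyl-2-{(1R,2R)-2-methyl-3-oxo-2-[2-(triphenyl-λ5-phosphanylidene)ethyl]cyclohexyl}propanal | O=CC(C)(C)[C@H]1CCCC(=O)[C@]1(C)CC=P(c2ccccc2)(c2ccccc2)c2ccccc2 | intermediate
8 | (4aR,8aR)-5,5,8a-trimethyl-3,4,4a,5,8,8a-hexahydronaphthalen-1(2H)-one (trans-fused) | O=C1CCC[C@@H]2C(C)(C)C=CC[C@@]12C | intermediate
9 | (4aR,8aR)-5,5,8a-trimethyl-2-methylidene-3,4,4a,5,8,8a-hexahydronaphthalen-1(2H)-one | O=C1C(=C)CC[C@@H]2C(C)(C)C=CC[C@@]12C | intermediate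
10 | (2R,4aR,8aR)-2,5,5,8a-tetramethyloctahydronaphthalen-1(2H)-one (2-methyl axial, cis to the 8a-methyl) | C[C@@H]1CC[C@@H]2C(C)(C)CCC[C@@]2(C)C1=O | intermediate
11 | (3R,5aR,9aR)-3,6,6,9a-tetramethyloctahydro-1-benzoxepin-2(3H)-one | C[C@@H]1CC[C@@H]2C(C)(C)CCC[C@@]2(C)OC1=O | intermediate
12 | (3R,5aR,9aR)-3,6,6,9a-tetramethyldecahydro-1-benzoxepin-2-ol (lactol; both anomers) | C[C@@H]1CC[C@@H]2C(C)(C)CCC[C@@]2(C)OC1O | intermediate
13 | (E)-geranylacetone [(5E)-6,10-dimethylundeca-5,9-dien-2-one] | CC(=O)CC/C=C(\C)CCC=C(C)C | starting material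
14 | 4-[(2R,3R)-3-{2-[(2R)-3,3-dimethyloxiran-2-yl]ethyl}-3-methyloxiran-2-yl]butan-2-one | CC(=O)CC[C@H]1O[C@]1(C)CC[C@H]1OC1(C)C | intermediate
15 | triethyl({4-[(2R,3R)-3-{2-[(2R)-3,3-dimethyloxiran-2-yl]ethyl}-3-methyloxiran-2-yl]but-1-en-2-yl}oxy)silane | C=C(O[Si](CC)(CC)CC)CC[C@H]1O[C@]1(C)CC[C@H]1OC1(C)C | intermediate
16 | (3R,5aR,9aR)-2,2,5a-trimethyl-3-(triethylsilyloxy)octahydro-1-benzoxepin-7(2H)-one (trans-fused) | O=C1C[C@@]2(C)CC[C@@H](O[Si](CC)(CC)CC)C(C)(C)O[C@@H]2CC1 | intermediate
17 | triethyl{[(3R,5aR,9aR)-2,2,5a-trimethyl-7-(trimethylsilyloxy)-2,3,4,5,5a,6,9,9a-octahydro-1-benzoxepin-3-yl]oxy}silane | C[Si](C)(C)OC=1C[C@@]2(C)CC[C@@H](O[Si](CC)(CC)CC)C(C)(C)O[C@@H]2CC=1 | intermediate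
18 | (3R,5aR,9aR)-2,2,5a-trimethyl-3-(triethylsilyloxy)-3,4,5,5a,6,9a-hexahydro-1-benzoxepin-7(2H)-one | O=C1C[C@@]2(C)CC[C@@H](O[Si](CC)(CC)CC)C(C)(C)O[C@@H]2C=C1 | intermediate
19 | (3R,5aR,6R,9aR)-6-[(benzyloxy)methyl]-2,2,5a-trimethyl-3-(triethylsilyloxy)-3,4,5,5a,6,9a-hexahydro-1-benzoxepin-7(2H)-one | c1ccccc1COC[C@H]1[C@@]2(C)CC[C@@H](O[Si](CC)(CC)CC)C(C)(C)O[C@@H]2C=CC1=O | intermediate
20 | (3R,5aR,6R,7S,9aR)-6-[(benzyloxy)methyl]-2,2,5a,7-tetramethyl-3-(triethylsilyloxy)-2,3,4,5,5a,6,7,9a-octahydro-1-benzoxepin-7-ol | c1ccccc1COC[C@H]1[C@@]2(C)CC[C@@H](O[Si](CC)(CC)CC)C(C)(C)O[C@@H]2C=C[C@]1(C)O | intermediate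
21 | (3R,5aR,6R,7S,9aR)-6-(hydroxymethyl)-2,2,5a,7-tetramethyldecahydro-1-benzoxepine-3,7-diol | OC[C@H]1[C@@]2(C)CC[C@@H](O)C(C)(C)O[C@@H]2CC[C@]1(C)O | intermediate
22 | (5aR,6S,7S,9aR)-7-hydroxy-2,2,5a,7-tetramethyl-3-oxodecahydro-1-benzoxepine-6-carbaldehyde | O=C[C@H]1[C@@]2(C)CCC(=O)C(C)(C)O[C@@H]2CC[C@]1(C)O | intermediate
23 | (5aR,6S,7S,9aR)-7-hydroxy-6-[(E)-2-iodoethenyl]-2,2,5a,7-tetramethyloctahydro-1-benzoxepin-3(2H)-one | I/C=C/[C@H]1[C@@]2(C)CCC(=O)C(C)(C)O[C@@H]2CC[C@]1(C)O | intermediate
24 | (2R)-4-[(1R,2R)-2-hydroxy-2,6,6-trimethylcyclohexyl]-2-methylbutanal | O=C[C@H](C)CC[C@@H]1C(C)(C)CCC[C@@]1(C)O | intermediate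
25 | (5aR,6S,7S,9aR)-7-hydroxy-6-{(1E,4R)-3-hydroxy-6-[(1R,2R)-2-hydroxy-2,6,6-trimethylcyclohexyl]-4-methylhex-1-en-1-yl}-2,2,5a,7-tetramethyloctahydro-1-benzoxepin-3(2H)-one (both carbinol epimers) | C[C@H](CC[C@@H]1C(C)(C)CCC[C@@]1(C)O)C(O)/C=C/[C@H]1[C@@]2(C)CCC(=O)C(C)(C)O[C@@H]2CC[C@]1(C)O | intermediate
26 | (5aR,6S,7S,9aR)-7-hydroxy-6-{(1E,4R)-6-[(1R,2R)-2-hydroxy-2,6,6-trimethylcyclohexyl]-4-methyl-3-oxohex-1-en-1-yl}-2,2,5a,7-tetramethyloctahydro-1-benzoxepin-3(2H)-one | C[C@H](CC[C@@H]1C(C)(C)CCC[C@@]1(C)O)C(=O)/C=C/[C@H]1[C@@]2(C)CCC(=O)C(C)(C)O[C@@H]2CC[C@]1(C)O | intermediate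
27 | CNP0307967.2: (5aR,6S,7S,9aR)-7-hydroxy-6-{(E)-2-[(2R,3R,5aR,9aR)-2-hydroxy-3,6,6,9a-tetramethyldecahydro-1-benzoxepin-2-yl]ethenyl}-2,2,5a,7-tetramethyloctahydro-1-benzoxepin-3(2H)-one | C[C@@H]1CC[C@@H]2C(C)(C)CCC[C@@]2(C)O[C@@]1(O)/C=C/[C@H]1[C@@]2(C)CCC(=O)C(C)(C)O[C@@H]2CC[C@]1(C)O | target

Total step count: 18. Longest linear sequence: 11 steps (steps 8 to 18, from 13); the left branch (steps 1 to 7) joins in step 17.

Steps most likely to fail

Step 3. The free enolate may be consumed by aldol addition to the aldehyde of a second molecule or by O-alkylation, or its C-alkylation next to the carbon that carries the tert-alkyl group may be too slow for the ylide to form. The fallback sets out from 4 and returns to 8 by separate, known operations. Wittig methylenation of the aldehyde (Ph3P=CH2, THF, 0 °C) would give trimethyl{[(3R)-2-methyl-3-(2-methylbut-3-en-2-yl)cyclohex-1-en-1-yl]oxy}silane F1. MeLi (THF, 0 °C) would convert it into lithium (3R)-2-methyl-3-(2-methylbut-3-en-2-yl)cyclohex-1-en-1-olate F2, and allyl iodide (−78 to 0 °C) should alkylate this enolate anti to the tert-alkyl group to give (2R,3R)-2-methyl-3-(2-methylbut-3-en-2-yl)-2-(prop-2-en-1-yl)cyclohexan-1-one F3. Ring-closing metathesis of the two terminal alkenes (second-generation Grubbs catalyst, CH2Cl2, 40 °C) then closes ring A at the same bond and delivers 8.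

Step 13. Facial selectivity may be poor because the methyl nucleophile has to pass the neighbouring axial benzyloxymethyl group, and enolisation of the hindered enone may compete. The fallback sets out from 19 and returns to 21. Hydrogenation (H2, Pd(OH)2/C, EtOAc) would saturate the ring alkene and remove the benzyl group to give (3R,5aR,6R,9aR)-6-(hydroxymethyl)-2,2,5a-trimethyl-3-(triethylsilyloxy)octahydro-1-benzoxepin-7(2H)-one F4. Dimethylsulfoxonium methylide (Me3S(O)I, NaH, DMSO), which adds reversibly and places the new carbon equatorially, should give the spiro-epoxide of F4 with axial oxygen F5. LiAlH4 (THF) would open the epoxide at its CH2 group to give (3R,5aR,6R,7S,9aR)-6-(hydroxymethyl)-2,2,5a,7-tetramethyl-3-(triethylsilyloxy)decahydro-1-benzoxepin-7-ol F6, and 1 M HCl in MeOH would remove the silyl group to give 21.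

Step 5. Hydrogen may be delivered to the exocyclic alkene from the face of the angular methyl group, or the axial methyl group may epimerise through the enol on the catalyst surface. The fallback sets out from 9 and returns to 10. Conjugate reduction with LiBH(s-Bu)3 (THF, −78 °C) would give lithium (4aR,8aR)-2,5,5,8a-tetramethyl-3,4,4a,5,8,8a-hexahydronaphthalen-1-olate F7. Kinetic protonation with 2,6-di-tert-butylphenol at −78 °C, on the face opposite the angular methyl group, should give (2R,4aR,8aR)-2,5,5,8a-tetramethyl-3,4,4a,5,8,8a-hexahydronaphthalen-1(2H)-one F8. Homogeneous hydrogenation of the ring A alkene (H2, RhCl(PPh3)3, benzene, rt) would then give 10 without contact of the ketone with a heterogeneous catalyst.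

Further compounds
F1 | step 3 | trimethyl{[(3R)-2-methyl-3-(2-methylbut-3-en-2-yl)cyclohex-1-en-1-yl]oxy}silane | C=CC(C)(C)[C@H]1CCCC(O[Si](C)(C)C)=C1C
F2 | step 3 | lithium (3R)-2-methyl-3-(2-methylbut-3-en-2-yl)cyclohex-1-en-1-olate | C=CC(C)(C)[C@H]1CCCC([O-])=C1C.[Li+]
F3 | step 3 | (2R,3R)-2-methyl-3-(2-methylbut-3-en-2-yl)-2-(prop-2-en-1-yl)cyclohexan-1-one | C=CC(C)(C)[C@H]1CCCC(=O)[C@]1(C)CC=C
F4 | step 13 | (3R,5aR,6R,9aR)-6-(hydroxymethyl)-2,2,5a-trimethyl-3-(triethylsilyloxy)octahydro-1-benzoxepin-7(2H)-one | OC[C@H]1[C@@]2(C)CC[C@@H](O[Si](CC)(CC)CC)C(C)(C)O[C@@H]2CCC1=O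
F5 | step 13 | spiro-epoxide of F4 at the former carbonyl carbon (epoxide oxygen axial and cis to the 5a-methyl group; CH2 equatorial) | OC[C@H]1[C@@]2(C)CC[C@@H](O[Si](CC)(CC)CC)C(C)(C)O[C@@H]2CC[C@@]13CO3
F6 | step 13 | (3R,5aR,6R,7S,9aR)-6-(hydroxymethyl)-2,2,5a,7-tetramethyl-3-(triethylsilyloxy)decahydro-1-benzoxepin-7-ol | OC[C@H]1[C@@]2(C)CC[C@@H](O[Si](CC)(CC)CC)C(C)(C)O[C@@H]2CC[C@]1(C)O
F7 | step 5 | lithium (4aR,8aR)-2,5,5,8a-tetramethyl-3,4,4a,5,8,8a-hexahydronaphthalen-1-olate | [Li+].[O-]C1=C(C)CC[C@@H]2C(C)(C)C=CC[C@@]12C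
F8 | step 5 | (2R,4aR,8aR)-2,5,5,8a-tetramethyl-3,4,4a,5,8,8a-hexahydronaphthalen-1(2H)-one | C[C@@H]1CC[C@@H]2C(C)(C)C=CC[C@@]2(C)C1=O
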